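**Plan**

- Locants of the target follow 1H-indene numbering (ring A: C1–C3, C3a, C7a; ring B: C3a–C7a). The C4 carboxyl lies γ,δ to the C6=C7 alkene (HO2C–C4–C5–C6=C7), and C4 and C7 face each other across ring B. The acid can therefore be tied back to C7 through oxygen as a δ-lactone, which is the feature that allows a ring-contracting Ireland–Claisen rearrangement.
- Retrosynthesis: that rearrangement cuts in one step the C4–C5 bond between the two quaternary carbons and the C6=C7 double bond (back to a C7–O bond), giving lactone 19. The triene arm is then cut at its central C–C bond, the lactone at C7–C(alkyne) and C–O, and ring A is stripped of ethyl, acetyl, acetate arm, vinyl and methyl.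
- Forward: ring A comes from (R)-4-silyloxycyclopentenone and is dressed by two conjugate additions, an enolate alkylation and a triflate coupling. The temporary lactone ring is closed by acetylide addition to the C7 ketone, the triene is attached, and ring B is closed last by the ring contraction, which also releases the acid.
- Stereochemistry: C1 is relayed from the silyloxy centre (anti cuprate addition). C7a and C3a follow from anti conjugate addition and alkylation. C4 is transferred from the lactone carbinol centre, and C5 from the E alkene geometry in the ring-enforced boat.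

Key step: step 11

Remark: (R)-4-[(tert-butyldimethylsilyl)oxy]cyclopent-2-en-1-one is taken as a purchasable enantiopure building block; the carbinol centre made in step 6 is not expected to form selectively and is secured by separation, with an equilibration given as fallback.

Step 1
Reactants: 1 (R)-4-[(tert-butyldimethylsilyl)oxy]cyclopent-2-en-1-one
Product: 3 (R)-4-methylcyclopent-2-en-1-one, via trans-3-methyl-4-silyloxycyclopentanone 2 (not isolated)
Conditions: Me2CuLi, Et2O, −78 °C; aq. NH4Cl; then DBU, CH2Cl2, 0 °C
Reagents that add atoms: lithium dimethylcuprate, [Li+].C[Cu-]C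
Why: Me2CuLi adds 1,4 anti to the silyloxy group to give 2, and DBU then expels silanolate from this β-silyloxy ketone by E1cB elimination, so the methyl-bearing carbon becomes the (R)-configured γ-carbon of the new enone (conjugate addition–β-elimination); short exposure at 0 °C should limit γ-deprotonation.

Step 2
Reactants: 3 (R)-4-methylcyclopent-2-en-1-one; 4 methyl bromoacetate
Product: 6 methyl 2-[(1R,2S,3R)-2-ethenyl-3-methyl-5-oxocyclopentyl]acetate, via bromomagnesium enolate 5 (not isolated)
Conditions: CH2=CHMgBr, CuBr·SMe2 (10 mol%), THF, −78 °C; then 4, HMPA, −78 to −20 °C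
Reagents that add atoms: vinylmagnesium bromide, C=C[Mg]Br
Why: copper-catalysed conjugate addition of the vinyl Grignard reagent should occur anti to the C4 methyl group, and 5 is then alkylated anti to the new vinyl group (tandem conjugate addition–enolate alkylation), giving the all-trans and thermodynamically preferred trisubstituted cyclopentanone.

Step 3
Reactants: 6 methyl 2-[(1R,2S,3R)-2-ethenyl-3-methyl-5-oxocyclopentyl]acetate
Product: 7 methyl 2-[(1R,4S,5S)-5-ethenyl-4-methyl-2-{[(trifluoromethyl)sulfonyl]oxy}cyclopent-2-en-1-yl]acetate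
Conditions: KN(SiMe3)2, THF, −78 °C; then PhNTf2, −78 to 0 °C
Reagents that add atoms: N-phenylbis(trifluoromethanesulfonimide), O=S(=O)(N(c1ccccc1)S(=O)(=O)C(F)(F)F)C(F)(F)F
Why: kinetic deprotonation should take place at the unsubstituted α-CH2 (the other α-carbon is tertiary and flanked, the ester α-protons are less acidic) and PhNTf2 triflates the oxygen (regioselective enol triflate formation); no stereocentre is touched.

Step 4
Reactants: 7 methyl 2-[(1R,4S,5S)-5-ethenyl-4-methyl-2-{[(trifluoromethyl)sulfonyl]oxy}cyclopent-2-en-1-yl]acetate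
Product: 8 methyl 2-[(1R,4S,5S)-5-ethenyl-2-ethyl-4-methylcyclopent-2-en-1-yl]acetate
Conditions: EtMgBr, Fe(acac)3 (5 mol%), THF/NMP, −30 °C
Reagents that add atoms: ethylmagnesium bromide, CC[Mg]Br
Why: Fe(acac)3-catalysed cross-coupling of alkenyl triflates with alkyl Grignard reagents (Kumada-type) is fast at low temperature and should leave the methyl ester and the vinyl group untouched.

Step 5
Reactants: 8 methyl 2-[(1R,4S,5S)-5-ethenyl-2-ethyl-4-methylcyclopent-2-en-1-yl]acetate
Product: 9 methyl 2-[(1R,4R,5S)-5-acetyl-2-ethyl-4-methylcyclopent-2-en-1-yl]acetate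
Conditions: PdCl2 (10 mol%), CuCl, O2 (1 atm), DMF/H2O (7:1), 23 °C
Reagents that add atoms: water, O
Why: Wacker oxidation (Markovnikov attack of water on the Pd-bound terminal alkene) should convert the monosubstituted vinyl group into the methyl ketone while the trisubstituted ring alkene stays inert; the α-stereocentre is already in its more stable all-trans arrangement.

Step 6
Reactants: 9 methyl 2-[(1R,4R,5S)-5-acetyl-2-ethyl-4-methylcyclopent-2-en-1-yl]acetate; 10 but-1-yne
Product: 12 (1S,4aR,7R,7aS)-1-(but-1-yn-1-yl)-5-ethyl-1,7-dimethyl-4,4a,7,7a-tetrahydrocyclopenta[c]pyran-3(1H)-one, via hydroxy ester alkoxide 11 (not isolated)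
Conditions: 10, n-BuLi, THF, −78 °C; CeCl3, −78 °C; then 9, −78 to 23 °C
Reagents that add atoms: none
Why: the weakly basic cerium acetylide should add to the ketone (not the ester) without enolisation and alkoxide 11 closes the δ-lactone on warming (1,2-addition, then acyl substitution); the two ring carbons flanking the acyl-bearing carbon differ only remotely, so little facial bias is expected and the (1S) epimer 12 (butynyl cis to H-7a) is separated by chromatography from its C1 epimer.

Step 7
Reactants: 13 (E)-cinnamaldehyde
Product: 14 (E)-but-1-en-3-yn-1-ylbenzene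
Conditions: Me3SiCHN2, LiN(iPr)2, THF, −78 to 23 °C
Reagents that add atoms: (trimethylsilyl)diazomethane, C[Si](C)(C)C=[N+]=[N-]
Why: 1,2-addition of lithiated Me3SiCHN2 to the aldehyde, Peterson-type elimination, loss of N2 and a 1,2-hydride shift should give the terminal alkyne (Colvin rearrangement) without touching the E alkene.

Step 8
Reactants: 14 (E)-but-1-en-3-yn-1-ylbenzene
Product: 16 [(1E,3E)-4-iodo-3-methylbuta-1,3-dien-1-yl]benzene, via alkenyldimethylalane 15 (not isolated)
Conditions: Me3Al, Cp2ZrCl2 (25 mol%), CH2Cl2, 0 to 23 °C; then I2, THF, −30 °C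
Reagents that add atoms: trimethylaluminium, C[Al](C)C; iodine, II
Why: zirconium-catalysed syn-carboalumination (Negishi) places methyl on the internal and aluminium on the terminal alkyne carbon, and iodinolysis of 15 with retention should give the (E)-2-methylalkenyl iodide.

Step 9
Reactants: 12 (1S,4aR,7R,7aS)-1-(but-1-yn-1-yl)-5-ethyl-1,7-dimethyl-4,4a,7,7a-tetrahydrocyclopenta[c]pyran-3(1H)-one; 16 [(1E,3E)-4-iodo-3-methylbuta-1,3-dien-1-yl]benzene
Product: 18 (1S,4aR,7R,7aS)-5-ethyl-1-[(1E,3E,5E)-2-ethyl-4-methyl-6-phenylhexa-1,3,5-trien-1-yl]-1,7-dimethyl-4,4a,7,7a-tetrahydrocyclopenta[c]pyran-3(1H)-one, via alkenylzirconocene chloride 17 (not isolated)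
Conditions: Cp2Zr(H)Cl, THF, 23 °C; then 16, Pd(PPh3)4 (5 mol%), ZnCl2 (20 mol%), THF, 23 to 40 °C
Reagents that add atoms: none
Why: Cp2Zr(H)Cl should add syn to the alkyne with zirconium on the carbon remote from the quaternary carbinol centre (steric control), and Negishi coupling of 17 with 16 proceeds with retention at both partners, so the ethyl group ends cis and the dienyl group trans to the carbinol carbon (E) with the lactone stereocentres untouched.

Step 10
Reactants: 18 (1S,4aR,7R,7aS)-5-ethyl-1-[(1E,3E,5E)-2-ethyl-4-methyl-6-phenylhexa-1,3,5-trien-1-yl]-1,7-dimethyl-4,4a,7,7a-tetrahydrocyclopenta[c]pyran-3(1H)-one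
Product: 19 C4-methyl derivative of 18 (methyl on the lactone α-carbon; either or both C4 epimers)
Conditions: LiN(iPr)2, THF, −78 °C; then MeI, −78 °C
Reagents that add atoms: iodomethane, CI
Why: deprotonation at the lactone α-CH2 and C-methylation at −78 °C (enolate alkylation) should be complete well below the temperature at which the allylic ester rearranges; the new centre may form as either epimer, which is of no consequence because it becomes trigonal in step 11.

Step 11
Reactants: 19 C4-methyl derivative of 18
Product: 22 (1R,3aR,4R,5S,7aS)-3,5-diethyl-1,4,7-trimethyl-5-[(1E,3E)-2-methyl-4-phenylbuta-1,3-dien-1-yl]-3a,4,5,7a-tetrahydro-1H-indene-4-carboxylic acid, via silyl ketene acetal 20 (not isolated), via trimethylsilyl ester 21 (not isolated)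
Conditions: Me3SiCl, Et3N, then LiN(iPr)2, THF, −78 to 23 °C; PhMe, 90 °C; then aq. citric acid, THF, 23 °C
Reagents that add atoms: none
Why: Deprotonation of 19 in the presence of Me3SiCl gives the cyclic silyl ketene acetal 20; a concerted, suprafacial [3,3] shift then breaks the tertiary allylic C–O bond at the lactone carbinol carbon (C7 of 22), joins the ketene acetal carbon to the ethyl-bearing alkene terminus (the C4–C5 bond of 22) and moves the double bond into the new ring (C6=C7 of 22), and hydrolysis of silyl ester 21 frees the acid. The closest known reaction type is the Ireland–Claisen rearrangement in its ring-contracting form, in which silyl ketene acetals of 6-alkenyl δ-lactones give cyclohex-3-ene-1-carboxylic acids. Ring B closes by exchange of the six-membered lactone for a six-membered carbocycle through a boat-like, bicyclo[2.2.2]-shaped transition state (the two-carbon ring-fusion bridge ties both ends of the array, so no chair is possible), with the lactone O–C(=O) bridge expelled as the exocyclic carboxyl group. The C4 stereocentre is set by chirality transfer from the (1S) carbinol carbon of 19, because the carboxyl carbon stays on the face the ring oxygen occupied, which is the face of H-3a. The C5 stereocentre is set by the E geometry of the migrating alkene together with the single twist sense of the boat that the trans ring fusion permits, which should turn the ethyl group to the face of the C4 methyl group and the dienyl group to the face of the carboxyl group. The step needs the [3,3] shift to outrun ionisation or elimination at the tertiary trienylic ester and C-silylation; the ring-fixed ketene acetal geometry, the pre-twisted trans-fused lactone, in situ O-silylation at −78 °C and a non-polar medium for the thermal stage are what secure this.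

**Compound list**

1 | (R)-4-[(tert-butyldimethylsilyl)oxy]cyclopent-2-en-1-one | O=C1C=C[C@H](O[Si](C)(C)C(C)(C)C)C1 | starting material
2 | (3R,4R)-4-[(tert-butyldimethylsilyl)oxy]-3-methylcyclopentan-1-one (methyl trans to silyloxy) | O=C1C[C@@H](C)[C@H](O[Si](C)(C)C(C)(C)C)C1 | intermediate
3 | (R)-4-methylcyclopent-2-en-1-one | O=C1C[C@@H](C)C=C1 | intermediate
4 | methyl bromoacetate | BrCC(=O)OC | starting material
5 | bromomagnesium trans-4-methyl-3-vinylcyclopent-1-en-1-olate (vinyl anti to methyl) | Br[Mg]OC1=C[C@@H](C=C)[C@H](C)C1 | intermediate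
6 | methyl 2-[(1R,2S,3R)-2-ethenyl-3-methyl-5-oxocyclopentyl]acetate (all-trans) | O=C1C[C@@H](C)[C@H](C=C)[C@H]1CC(=O)OC | intermediate
7 | methyl 2-[(1R,4S,5S)-5-ethenyl-4-methyl-2-{[(trifluoromethyl)sulfonyl]oxy}cyclopent-2-en-1-yl]acetate | O=S(=O)(OC1=C[C@@H](C)[C@H](C=C)[C@H]1CC(=O)OC)C(F)(F)F | intermediate
8 | methyl 2-[(1R,4S,5S)-5-ethenyl-2-ethyl-4-methylcyclopent-2-en-1-yl]acetate | CCC1=C[C@@H](C)[C@H](C=C)[C@H]1CC(=O)OC | intermediate
9 | methyl 2-[(1R,4R,5S)-5-acetyl-2-ethyl-4-methylcyclopent-2-en-1-yl]acetate | CCC1=C[C@@H](C)[C@H](C(C)=O)[C@H]1CC(=O)OC | intermediate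
10 | but-1-yne | CCC#C | starting material
11 | methyl 2-[(1R,4R,5S)-2-ethyl-5-[(2S)-2-hydroxyhex-3-yn-2-yl]-4-methylcyclopent-2-en-1-yl]acetate (present as its alkoxide, drawn as the alcohol) | CCC1=C[C@@H](C)[C@H]([C@](C)(O)C#CCC)[C@H]1CC(=O)OC | intermediate
12 | (1S,4aR,7R,7aS)-1-(but-1-yn-1-yl)-5-ethyl-1,7-dimethyl-4,4a,7,7a-tetrahydrocyclopenta[c]pyran-3(1H)-one (trans-fused; butynyl cis to H-7a) | CCC1=C[C@@H](C)[C@@H]2[C@@](C)(C#CCC)OC(=O)C[C@@H]12 | intermediate
13 | (E)-cinnamaldehyde | O=C/C=C/c1ccccc1 | starting material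
14 | (E)-but-1-en-3-yn-1-ylbenzene | C#C/C=C/c1ccccc1 | intermediate
15 | dimethyl[(1E,3E)-2-methyl-4-phenylbuta-1,3-dien-1-yl]alane | C[Al](C)/C=C(C)/C=C/c1ccccc1 | intermediate
16 | [(1E,3E)-4-iodo-3-methylbuta-1,3-dien-1-yl]benzene | I/C=C(C)/C=C/c1ccccc1 | intermediate
17 | alkenylzirconocene chloride from 12 (Cp2ZrCl on the ethyl-bearing alkene carbon, trans to the carbinol carbon; Cp rings drawn σ-bound) | CCC1=C[C@@H](C)[C@@H]2[C@@](C)(/C=C(CC)/[Zr](Cl)(C3C=CC=C3)C3C=CC=C3)OC(=O)C[C@@H]12 | intermediate
18 | (1S,4aR,7R,7aS)-5-ethyl-1-[(1E,3E,5E)-2-ethyl-4-methyl-6-phenylhexa-1,3,5-trien-1-yl]-1,7-dimethyl-4,4a,7,7a-tetrahydrocyclopenta[c]pyran-3(1H)-one | CCC1=C[C@@H](C)[C@@H]2[C@@](C)(/C=C(CC)/C=C(C)/C=C/c3ccccc3)OC(=O)C[C@@H]12 | intermediate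
19 | C4-methyl derivative of 18 (methyl on the lactone α-carbon, configuration there left open; other centres as in 18) | CCC1=C[C@@H](C)[C@@H]2[C@@](C)(/C=C(CC)/C=C(C)/C=C/c3ccccc3)OC(=O)C(C)[C@@H]12 | intermediate
20 | trimethylsilyl ketene acetal of 19 (3-trimethylsilyloxy-1,4a,7,7a-tetrahydrocyclopenta[c]pyran) | CCC1=C[C@@H](C)[C@@H]2[C@@](C)(/C=C(CC)/C=C(C)/C=C/c3ccccc3)OC(O[Si](C)(C)C)=C(C)[C@@H]12 | intermediate
21 | trimethylsilyl ester of 22 | CCC1=C[C@@H](C)[C@@H]2C(C)=C[C@@](/C=C(C)/C=C/c3ccccc3)(CC)[C@](C)(C(=O)O[Si](C)(C)C)[C@@H]12 | intermediate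
22 | (1R,3aR,4R,5S,7aS)-3,5-diethyl-1,4,7-trimethyl-5-[(1E,3E)-2-methyl-4-phenylbuta-1,3-dien-1-yl]-3a,4,5,7a-tetrahydro-1H-indene-4-carboxylic acid | CCC1=C[C@@H](C)[C@@H]2C(C)=C[C@@](/C=C(C)/C=C/c3ccccc3)(CC)[C@](C)(C(=O)O)[C@@H]12 | target

**Step count and risks**

Total step count: 11. Longest linear sequence: 9 (steps 1–6, 9, 10, 11); steps 7 and 8 form the side branch.

Steps most likely to fail:

1. Step 11. The [3,3] shift through the crowded boat must build two adjacent quaternary carbons and may be slow. Ionisation of the tertiary trienylic C–O bond, elimination, or a stepwise path with loss of stereochemical fidelity could then compete. The fallback sets out from 12 and returns at 22; it carries a slim propynyl group, which does not stabilise a cation, through the rearrangement and builds the diene afterwards. Lactone 12 is hydrozirconated (Cp2Zr(H)Cl) and iodinated (I2) to the (E)-alkenyl iodide F1. Sonogashira coupling with propyne (PdCl2(PPh3)2, CuI, Et3N) gives the enyne lactone F2. α-Methylation as in step 10 gives its C4-methyl derivative F3. The Ireland–Claisen ring contraction under the conditions of step 11 gives the propynyl acid F4. Hydrozirconation of its alkyne (zirconium on the methyl-bearing carbon) and Negishi coupling with (E)-β-bromostyrene (Pd(PPh3)4, ZnCl2) then gives 22.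

2. Step 6. The acetylide addition may show poor or adverse facial selectivity at the ketone, so that much of the material ends as the unwanted carbinol epimer. The fallback sets out from 9 and returns at 12; it corrects the centre under thermodynamic control through a Nicholas cation. Step 6 is run without separation to give 12 together with its C1 epimer F5. Co2(CO)8 in CH2Cl2 converts both into their alkyne–Co2(CO)6 complexes, the complex of the epimer F6 and the complex of 12 F7. BF3·OEt2 ionises the tertiary propargylic C–O bond reversibly and the carboxyl group recloses. The very bulky cluster should settle in the equatorial position of the trans-fused lactone, which is the arrangement of F7. Oxidative decomplexation with (NH4)2Ce(NO3)6 (acetone, 0 °C) returns 12.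

3. Step 9. Hydride may attack the lactone carbonyl, zirconium may end up next to the carbinol carbon (followed by β-elimination of the carboxylate to an allene), or transmetalation of the hindered alkenylmetal may be slow. The fallback sets out from 16 and 9 and returns at 18; it assembles the triene first and adds it to the ketone as a nucleophile. Sonogashira coupling of 16 with ethynyltrimethylsilane (PdCl2(PPh3)2, CuI, Et3N) gives the silyl dienyne F8. K2CO3 in MeOH gives the terminal dienyne F9. syn-Carbocupration with EtCu·MgBr2 (from EtMgBr and CuBr·SMe2, Et2O, −25 °C) and iodinolysis give the trienyl iodide F10. Iodine–lithium exchange (t-BuLi, −78 °C), CeCl3 and addition to 9, with lactonisation on warming as in step 6, give 18 after separation from its carbinol epimer F11.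

Further compounds
F1 | step 11 | (1S,4aR,7R,7aS)-5-ethyl-1-[(1E)-2-iodobut-1-en-1-yl]-1,7-dimethyl-4,4a,7,7a-tetrahydrocyclopenta[c]pyran-3(1H)-one | CCC1=C[C@@H](C)[C@@H]2[C@@](C)(/C=C(CC)/I)OC(=O)C[C@@H]12
F2 | step 11 | enyne lactone, the 1-[(1E)-2-ethylpent-1-en-3-yn-1-yl] analogue of 12 | CCC1=C[C@@H](C)[C@@H]2[C@@](C)(/C=C(CC)/C#CC)OC(=O)C[C@@H]12
F3 | step 11 | C4-methyl derivative of F2 (configuration at C4 left open) | CCC1=C[C@@H](C)[C@@H]2[C@@](C)(/C=C(CC)/C#CC)OC(=O)C(C)[C@@H]12
F4 | step 11 | 5-(prop-1-yn-1-yl) analogue of 22 (propynyl in place of the dienyl group) | CCC1=C[C@@H](C)[C@@H]2C(C)=C[C@@](C#CC)(CC)[C@](C)(C(=O)O)[C@@H]12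
F5 | step 6 | C1 epimer of 12 | CCC1=C[C@@H](C)[C@@H]2[C@](C)(C#CCC)OC(=O)C[C@@H]12
F6 | step 6 | alkyne–Co2(CO)6 complex of F5 | CCC1=C[C@@H](C)[C@@H]2[C@](C)(C34[Co]5(=C=O)(=C=O)(=C=O)[Co]3(=C=O)(=C=O)(=C=O)C45CC)OC(=O)C[C@@H]12
F7 | step 6 | alkyne–Co2(CO)6 complex of 12 | CCC1=C[C@@H](C)[C@@H]2[C@@](C)(C34[Co]5(=C=O)(=C=O)(=C=O)[Co]3(=C=O)(=C=O)(=C=O)C45CC)OC(=O)C[C@@H]12
F8 | step 9 | trimethyl[(3E,5E)-4-methyl-6-phenylhexa-3,5-dien-1-yn-1-yl]silane | C[Si](C)(C)C#C/C=C(C)/C=C/c1ccccc1
F9 | step 9 | [(1E,3E)-3-methylhexa-1,3-dien-5-yn-1-yl]benzene | C#C/C=C(C)/C=C/c1ccccc1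
F10 | step 9 | [(1E,3E,5E)-5-ethyl-6-iodo-3-methylhexa-1,3,5-trien-1-yl]benzene | I/C=C(CC)/C=C(C)/C=C/c1ccccc1
F11 | step 9 | C1 epimer of 18 | CCC1=C[C@@H](C)[C@@H]2[C@](C)(/C=C(CC)/C=C(C)/C=C/c3ccccc3)OC(=O)C[C@@H]12
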